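**Retrosynthetic overview**
- Target 27 is cut at C5'–C6' of the side chain (Stille coupling) into allylic bromide 21 and (S,E)-vinylstannane 25. Both tertiary C–O stereocentres come from one Sharpless epoxide of geraniol (2) and are never broken afterwards.
- 21 goes back to chromenyl boronate 17 (C–B to C6–OH, silylation, SeO2 oxidation of the E-methyl, bromination). 17 goes back to 4-silyloxychroman boronate 14 by desilylation and dehydration, so C3=C4 of ring B is made last.
- The strategy rests on benzene ring A (C4a, C5, C6, C7, C8, C8a). It carries O1 on C8a, CH3 on C8, OH on C6 and C4 on C4a, and shares the C4a–C8a bond with pyran ring B. A [2+2+2] cycloaddition of the O1-tethered ynol-ether diyne 12 with ethynylboronate 13 therefore builds both rings: ring B closes first in the metallacycle, ring A on alkyne insertion (bonds C4a–C8a, C5–C6, C7–C8).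
- The tether of 12 is saturated at C3–C4 and carries a silyloxy group on C4. A cis-alkene there would make the ynol ether an allyl alkynyl ether, which undergoes [3,3] shift to a ketene far below room temperature. 12 comes from 2 by directed epoxide reduction, oxidation, alkynylation, silylation and alkoxide/trichloroethylene ynol ether formation.
- 25 comes from 2 by epoxy chloride fragmentation to the (S)-propargylic carbinol 24 and hydrostannation.

Key step: step 8

Remark: the silyloxy/hydroxy carbon made in step 4 (C3 of 6, 7, 9–12; C4 of 14–16) is carried as a mixture of both epimers, since it becomes sp2 in step 10.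

**Route**

Step 1
Reactants: 1 geraniol
Product: 2 [(2S,3S)-3-methyl-3-(4-methylpent-3-en-1-yl)oxiran-2-yl]methanol
Conditions: Ti(OiPr)4 (5 mol %), L-(+)-diethyl tartrate (6 mol %), t-BuOOH, 4 Å MS, CH2Cl2, −20 °C
Reagents that add atoms: tert-butyl hydroperoxide, CC(C)(C)OO
Why: Sharpless asymmetric epoxidation; the titanium–L-(+)-tartrate catalyst delivers oxygen to the face of the allylic alkene that gives the (2S,3S)-epoxide (catalyst control of both new stereocentres) and leaves the remote trisubstituted alkene alone.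

Step 2
Reactants: 2 [(2S,3S)-3-methyl-3-(4-methylpent-3-en-1-yl)oxiran-2-yl]methanol
Product: 3 (3S)-3,7-dimethyloct-6-ene-1,3-diol
Conditions: NaAlH2(OCH2CH2OCH3)2 (Red-Al), THF, 0 °C to rt
Reagents that add atoms: none
Why: Hydroxyl-directed reductive epoxide opening; the C1 alkoxyaluminate delivers hydride to C2, so the C3–O bond keeps its configuration and the 1,3-diol should result.

Step 3
Reactants: 3 (3S)-3,7-dimethyloct-6-ene-1,3-diol
Product: 4 (3S)-3-hydroxy-3,7-dimethyloct-6-enal
Conditions: TEMPO (10 mol %), PhI(OAc)2, CH2Cl2, rt; used crude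
Reagents that add atoms: none
Why: Oxoammonium (TEMPO/PhI(OAc)2) oxidation converts only the primary alcohol, since the tertiary alcohol cannot be oxidised, and the near-neutral medium should avoid dehydration of the β-hydroxy aldehyde.

Step 4
Reactants: 4 (3S)-3-hydroxy-3,7-dimethyloct-6-enal; 5 trimethylsilylacetylene
Product: 6 (5S)-5,9-dimethyl-1-(trimethylsilyl)dec-8-en-1-yne-3,5-diol (both C3 epimers)
Conditions: 5, n-BuLi, THF, −78 °C (3 equiv of acetylide); then 4, −78 °C
Reagents that add atoms: none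
Why: 1,2-Addition of a lithium acetylide to an aldehyde at low temperature; the first equivalent only deprotonates the tertiary hydroxyl, and the new carbinol centre is left uncontrolled because it is erased in step 10.

Step 5
Reactants: 6 (5S)-5,9-dimethyl-1-(trimethylsilyl)dec-8-en-1-yne-3,5-diol
Product: 7 (5S)-5,9-dimethyl-3-[(triisopropylsilyl)oxy]-1-(trimethylsilyl)dec-8-en-1-yn-5-ol
Conditions: TIPSOTf (1.1 equiv), 2,6-lutidine, CH2Cl2, −78 to −20 °C
Reagents that add atoms: triisopropylsilyl trifluoromethanesulfonate, CC(C)[Si](C(C)C)(C(C)C)OS(=O)(=O)C(F)(F)F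
Why: Silylation with a bulky silyl triflate is selective for the secondary propargylic hydroxyl over the tertiary one, and triisopropylsilyl is chosen because it resists oxygen-to-oxygen migration under the basic conditions of step 6.

Step 6
Reactants: 7 (5S)-5,9-dimethyl-3-[(triisopropylsilyl)oxy]-1-(trimethylsilyl)dec-8-en-1-yn-5-ol; 8 trichloroethylene
Product: 11 (5S)-5,9-dimethyl-5-(prop-1-yn-1-yloxy)-3-[(triisopropylsilyl)oxy]-1-(trimethylsilyl)dec-8-en-1-yne, via dichlorovinyl ether 9 (not isolated), via lithium alkoxyacetylide 10 (not isolated)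
Conditions: KH, THF, 0 °C to rt; 8, −50 °C to rt; n-BuLi (2.5 equiv), −78 to −40 °C; MeI, HMPA, −78 to 0 °C; work-up below 25 °C, Et3N-washed silica
Reagents that add atoms: iodomethane, CI
Why: Ynol ether synthesis by addition of the potassium alkoxide to dichloroacetylene formed in the flask, HCl elimination and chlorine–lithium exchange with n-BuLi, then C-methylation of the lithium alkoxyacetylide; the C5–O bond is not involved, so the (S) configuration is kept.

Step 7
Reactants: 11 (5S)-5,9-dimethyl-5-(prop-1-yn-1-yloxy)-3-[(triisopropylsilyl)oxy]-1-(trimethylsilyl)dec-8-en-1-yne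
Product: 12 (5S)-5,9-dimethyl-5-(prop-1-yn-1-yloxy)-3-[(triisopropylsilyl)oxy]dec-8-en-1-yne
Conditions: K2CO3, MeOH, 0 °C to rt
Reagents that add atoms: none
Why: Base-mediated methanolysis (protodesilylation) cleaves only the alkynyl C–Si bond; the silyl ether and the ynol ether are stable to carbonate in methanol.

Step 8
Reactants: 12 (5S)-5,9-dimethyl-5-(prop-1-yn-1-yloxy)-3-[(triisopropylsilyl)oxy]dec-8-en-1-yne; 13 2-ethynyl-4,4,5,5-tetramethyl-1,3,2-dioxaborolane
Product: 14 (2S)-2,8-dimethyl-2-(4-methylpent-3-en-1-yl)-6-(4,4,5,5-tetramethyl-1,3,2-dioxaborolan-2-yl)-4-[(triisopropylsilyl)oxy]-3,4-dihydro-2H-chromene (both C4 epimers)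
Conditions: Cp*RuCl(cod) (10 mol %), 13 (3 equiv), ClCH2CH2Cl, 20 °C, slow addition of 12
Reagents that add atoms: none
Why: Proposed new method: after loss of cyclooctadiene the divalent ruthenium fragment Cp*RuCl should bind the ynol-ether alkyne and the terminal alkyne of 12 and couple them oxidatively at their inner carbons (C8a–C4a) to a ruthenacyclopentadiene fused to the new pyran ring B; insertion of 13 at the unsubstituted Ru–C5 terminus and reductive elimination then form C5–C6 and C7–C8 and release aromatic ring A. The closest known reactions are Cp*RuCl(cod)-catalysed [2+2+2] cycloadditions of tethered 1,6- and 1,7-diynes with terminal alkynes and alkynylboronates, and cyclotrimerisations with alkoxyalkyne or ynamide partners; a diyne with an ynol-ether terminus and the oxygen in the tether has not been shown. Ring B closes as the six-membered ring annulated to the metallacycle in the oxidative cyclisation (helped by the Thorpe–Ingold effect of quaternary C2), and ring A closes by alkyne insertion and reductive elimination with aromatisation. No new stereocentre is set: the O1–C2 bond of the (S)-ether is never broken, and the C4 silyloxy centre is an epimer mixture that is erased in step 10. The step needs boron on C6 and not on C7, which the steric clash between the pinacolboryl group and the C8 methyl on the ruthenacycle should secure (meta placement); it also needs the diyne to survive, which the saturated C3–C4 tether (no allyl alkynyl ether, so no [3,3] shift) and reaction at room temperature (no retro-ene loss of a ketene from the tertiary-alkyl ynol ether) are meant to secure.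

Step 9
Reactants: 14 (2S)-2,8-dimethyl-2-(4-methylpent-3-en-1-yl)-6-(4,4,5,5-tetramethyl-1,3,2-dioxaborolan-2-yl)-4-[(triisopropylsilyl)oxy]-3,4-dihydro-2H-chromene
Product: 15 (2S)-2,8-dimethyl-2-(4-methylpent-3-en-1-yl)-6-(4,4,5,5-tetramethyl-1,3,2-dioxaborolan-2-yl)-3,4-dihydro-2H-chromen-4-ol (both C4 epimers)
Conditions: TBAF, THF, 0 °C to rt
Reagents that add atoms: none
Why: Fluoride-mediated silyl ether cleavage; the aryl pinacol boronate binds fluoride only reversibly and should be returned on aqueous work-up.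

Step 10
Reactants: 15 (2S)-2,8-dimethyl-2-(4-methylpent-3-en-1-yl)-6-(4,4,5,5-tetramethyl-1,3,2-dioxaborolan-2-yl)-3,4-dihydro-2H-chromen-4-ol
Product: 17 (2S)-2,8-dimethyl-2-(4-methylpent-3-en-1-yl)-6-(4,4,5,5-tetramethyl-1,3,2-dioxaborolan-2-yl)-2H-chromene, via C4 mesylate 16 (not isolated)
Conditions: MsCl, Et3N (5 equiv), CH2Cl2, 0 °C to reflux
Reagents that add atoms: none
Why: Sulfonylation–elimination (dehydration); the benzylic mesylate, activated by the ring oxygen ortho to C4a, loses methanesulfonate and a C3 proton under basic conditions, which avoids acid-induced cation–olefin cyclisation onto the side-chain alkene, and both C4 epimers converge while C2 is untouched.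

Step 11
Reactants: 17 (2S)-2,8-dimethyl-2-(4-methylpent-3-en-1-yl)-6-(4,4,5,5-tetramethyl-1,3,2-dioxaborolan-2-yl)-2H-chromene
Product: 18 (2S)-2,8-dimethyl-2-(4-methylpent-3-en-1-yl)-2H-chromen-6-ol
Conditions: NaBO3·4H2O, THF/H2O, rt
Reagents that add atoms: sodium perborate tetrahydrate, [Na+].[O-]OB=O.O.O.O.O
Why: Oxidation of the aryl C–B bond (1,2-aryl shift in the peroxoborate, then hydrolysis) with mild perborate should leave both alkenes untouched.

Step 12
Reactants: 18 (2S)-2,8-dimethyl-2-(4-methylpent-3-en-1-yl)-2H-chromen-6-ol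
Product: 19 tert-butyl{[(2S)-2,8-dimethyl-2-(4-methylpent-3-en-1-yl)-2H-chromen-6-yl]oxy}dimethylsilane
Conditions: TBSCl, imidazole, DMF, rt
Reagents that add atoms: tert-butyldimethylsilyl chloride, CC(C)(C)[Si](C)(C)Cl
Why: Standard phenol silylation protects the oxidation-prone hydroquinone monoether before the allylic oxidation.

Step 13
Reactants: 19 tert-butyl{[(2S)-2,8-dimethyl-2-(4-methylpent-3-en-1-yl)-2H-chromen-6-yl]oxy}dimethylsilane
Product: 20 (2E)-5-[(2S)-6-{[tert-butyl(dimethyl)silyl]oxy}-2,8-dimethyl-2H-chromen-2-yl]-2-methylpent-2-en-1-ol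
Conditions: SeO2 (0.5 equiv), t-BuOOH, salicylic acid (cat.), CH2Cl2, rt, stopped at partial conversion
Reagents that add atoms: selenium dioxide, O=[Se]=O (oxygen carrier, reoxidised in the flask); tert-butyl hydroperoxide, CC(C)(C)OO
Why: Riley allylic oxidation (ene reaction, then [2,3]-sigmatropic shift) attacks the E-methyl of the terminal trisubstituted alkene and so fixes the E geometry of the new allylic alcohol; the chromene alkene has no allylic C–H.

Step 14
Reactants: 20 (2E)-5-[(2S)-6-{[tert-butyl(dimethyl)silyl]oxy}-2,8-dimethyl-2H-chromen-2-yl]-2-methylpent-2-en-1-ol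
Product: 21 {[(2S)-2-[(3E)-5-bromo-4-methylpent-3-en-1-yl]-2,8-dimethyl-2H-chromen-6-yl]oxy}(tert-butyl)dimethylsilane
Conditions: CBr4, PPh3, CH2Cl2, −20 to 0 °C
Reagents that add atoms: carbon tetrabromide, BrC(Br)(Br)Br
Why: Appel bromination; bromide displaces the alkoxyphosphonium at the primary allylic carbon under neutral conditions without allylic transposition.

Step 15
Reactants: 2 [(2S,3S)-3-methyl-3-(4-methylpent-3-en-1-yl)oxiran-2-yl]methanol
Product: 22 (2R,3S)-2-(chloromethyl)-3-methyl-3-(4-methylpent-3-en-1-yl)oxirane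
Conditions: PPh3, CCl4, NaHCO3, reflux
Reagents that add atoms: carbon tetrachloride, ClC(Cl)(Cl)Cl
Why: Appel chlorination under buffered conditions keeps the acid-labile epoxide intact; the descriptor at C2 changes to R only through the priority change.

Step 16
Reactants: 22 (2R,3S)-2-(chloromethyl)-3-methyl-3-(4-methylpent-3-en-1-yl)oxirane
Product: 24 (3S)-3,7-dimethyloct-6-en-1-yn-3-ol, via lithium chlorovinyl alkoxide 23 (not isolated)
Conditions: n-BuLi (3.2 equiv), THF, −40 to −20 °C
Reagents that add atoms: none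
Why: Base-induced fragmentation of a 2,3-epoxy chloride (deprotonation next to chlorine, epoxide opening, then loss of HCl) gives the tertiary propargylic alcohol; the C3–O bond is not broken, so the epoxide carbon keeps its (S) configuration.

Step 17
Reactants: 24 (3S)-3,7-dimethyloct-6-en-1-yn-3-ol
Product: 25 (1E,3S)-3,7-dimethyl-1-(tributylstannyl)octa-1,6-dien-3-ol
Conditions: Bu3SnH (slow addition), PdCl2(PPh3)2 (2 mol %), THF, 0 °C
Reagents that add atoms: tributyltin hydride, CCCC[SnH](CCCC)CCCC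
Why: Palladium-catalysed hydrostannation is a syn addition, and the bulk of the tertiary carbinol should direct tin to the terminal carbon, giving the E-vinylstannane.

Step 18
Reactants: 21 {[(2S)-2-[(3E)-5-bromo-4-methylpent-3-en-1-yl]-2,8-dimethyl-2H-chromen-6-yl]oxy}(tert-butyl)dimethylsilane; 25 (1E,3S)-3,7-dimethyl-1-(tributylstannyl)octa-1,6-dien-3-ol
Product: 26 (2S)-6-{[tert-butyl(dimethyl)silyl]oxy}-2-[(3E,6E,8S)-8-hydroxy-4,8,12-trimethyltrideca-3,6,11-trien-1-yl]-2,8-dimethyl-2H-chromene
Conditions: Pd2(dba)3 (5 mol %), AsPh3 (20 mol %), THF, 50 °C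
Reagents that add atoms: none
Why: Stille coupling; oxidative addition of the allylic bromide, transmetallation and reductive elimination at the less hindered CH2 terminus join C5' to C6' with retention of both alkene geometries, and the free tertiary alcohol is tolerated.

Step 19
Reactants: 26 (2S)-6-{[tert-butyl(dimethyl)silyl]oxy}-2-[(3E,6E,8S)-8-hydroxy-4,8,12-trimethyltrideca-3,6,11-trien-1-yl]-2,8-dimethyl-2H-chromene
Product: 27 (2S)-2-[(3E,6E,8S)-8-hydroxy-4,8,12-trimethyltrideca-3,6,11-trien-1-yl]-2,8-dimethyl-2H-chromen-6-ol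
Conditions: TBAF, THF, 0 °C, degassed
Reagents that add atoms: none
Why: Fluoride cleavage of the aryl silyl ether is fast at 0 °C and should leave the tertiary allylic alcohol, the skipped diene and the chromene untouched.

**Compound list**
1 | geraniol, (2E)-3,7-dimethylocta-2,6-dien-1-ol | CC(C)=CCC/C(C)=C/CO | starting material
2 | [(2S,3S)-3-methyl-3-(4-methylpent-3-en-1-yl)oxiran-2-yl]methanol | CC(C)=CCC[C@]1(C)O[C@H]1CO | intermediate
3 | (3S)-3,7-dimethyloct-6-ene-1,3-diol | CC(C)=CCC[C@](C)(O)CCO | intermediate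
4 | (3S)-3-hydroxy-3,7-dimethyloct-6-enal | CC(C)=CCC[C@](C)(O)CC=O | intermediate
5 | trimethylsilylacetylene | C#C[Si](C)(C)C | starting material
6 | (5S)-5,9-dimethyl-1-(trimethylsilyl)dec-8-en-1-yne-3,5-diol (both C3 epimers) | CC(C)=CCC[C@](C)(O)CC(O)C#C[Si](C)(C)C | intermediate
7 | (5S)-5,9-dimethyl-3-[(triisopropylsilyl)oxy]-1-(trimethylsilyl)dec-8-en-1-yn-5-ol | CC(C)=CCC[C@](C)(O)CC(O[Si](C(C)C)(C(C)C)C(C)C)C#C[Si](C)(C)C | intermediate
8 | trichloroethylene | ClC=C(Cl)Cl | starting material
9 | (5S)-5-{[(E)-1,2-dichloroethenyl]oxy}-5,9-dimethyl-3-[(triisopropylsilyl)oxy]-1-(trimethylsilyl)dec-8-en-1-yne | CC(C)=CCC[C@](C)(O/C(Cl)=C\Cl)CC(O[Si](C(C)C)(C(C)C)C(C)C)C#C[Si](C)(C)C | intermediate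
10 | lithium alkoxyacetylide of the same ether, (5S)-5-[(lithioethynyl)oxy]-5,9-dimethyl-3-[(triisopropylsilyl)oxy]-1-(trimethylsilyl)dec-8-en-1-yne | CC(C)=CCC[C@](C)(OC#C[Li])CC(O[Si](C(C)C)(C(C)C)C(C)C)C#C[Si](C)(C)C | intermediate
11 | (5S)-5,9-dimethyl-5-(prop-1-yn-1-yloxy)-3-[(triisopropylsilyl)oxy]-1-(trimethylsilyl)dec-8-en-1-yne | CC(C)=CCC[C@](C)(OC#CC)CC(O[Si](C(C)C)(C(C)C)C(C)C)C#C[Si](C)(C)C | intermediate
12 | (5S)-5,9-dimethyl-5-(prop-1-yn-1-yloxy)-3-[(triisopropylsilyl)oxy]dec-8-en-1-yne | CC(C)=CCC[C@](C)(OC#CC)CC(O[Si](C(C)C)(C(C)C)C(C)C)C#C | intermediate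
13 | 2-ethynyl-4,4,5,5-tetramethyl-1,3,2-dioxaborolane (ethynylboronic acid pinacol ester) | C#CB1OC(C)(C)C(C)(C)O1 | starting material
14 | (2S)-2,8-dimethyl-2-(4-methylpent-3-en-1-yl)-6-(4,4,5,5-tetramethyl-1,3,2-dioxaborolan-2-yl)-4-[(triisopropylsilyl)oxy]-3,4-dihydro-2H-chromene (both C4 epimers) | CC(C)=CCC[C@@]1(C)CC(O[Si](C(C)C)(C(C)C)C(C)C)c2cc(B3OC(C)(C)C(C)(C)O3)cc(C)c2O1 | intermediate
15 | (2S)-2,8-dimethyl-2-(4-methylpent-3-en-1-yl)-6-(4,4,5,5-tetramethyl-1,3,2-dioxaborolan-2-yl)-3,4-dihydro-2H-chromen-4-ol (both C4 epimers) | CC(C)=CCC[C@@]1(C)CC(O)c2cc(B3OC(C)(C)C(C)(C)O3)cc(C)c2O1 | intermediate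
16 | 4-methanesulfonate of 15 | CC(C)=CCC[C@@]1(C)CC(OS(C)(=O)=O)c2cc(B3OC(C)(C)C(C)(C)O3)cc(C)c2O1 | intermediate
17 | (2S)-2,8-dimethyl-2-(4-methylpent-3-en-1-yl)-6-(4,4,5,5-tetramethyl-1,3,2-dioxaborolan-2-yl)-2H-chromene | CC(C)=CCC[C@@]1(C)C=Cc2cc(B3OC(C)(C)C(C)(C)O3)cc(C)c2O1 | intermediate
18 | (2S)-2,8-dimethyl-2-(4-methylpent-3-en-1-yl)-2H-chromen-6-ol | CC(C)=CCC[C@@]1(C)C=Cc2cc(O)cc(C)c2O1 | intermediate
19 | tert-butyl{[(2S)-2,8-dimethyl-2-(4-methylpent-3-en-1-yl)-2H-chromen-6-yl]oxy}dimethylsilane | CC(C)=CCC[C@@]1(C)C=Cc2cc(O[Si](C)(C)C(C)(C)C)cc(C)c2O1 | intermediate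
20 | (2E)-5-[(2S)-6-{[tert-butyl(dimethyl)silyl]oxy}-2,8-dimethyl-2H-chromen-2-yl]-2-methylpent-2-en-1-ol | OC/C(C)=C/CC[C@@]1(C)C=Cc2cc(O[Si](C)(C)C(C)(C)C)cc(C)c2O1 | intermediate
21 | {[(2S)-2-[(3E)-5-bromo-4-methylpent-3-en-1-yl]-2,8-dimethyl-2H-chromen-6-yl]oxy}(tert-butyl)dimethylsilane | BrC/C(C)=C/CC[C@@]1(C)C=Cc2cc(O[Si](C)(C)C(C)(C)C)cc(C)c2O1 | intermediate
22 | (2R,3S)-2-(chloromethyl)-3-methyl-3-(4-methylpent-3-en-1-yl)oxirane | CC(C)=CCC[C@]1(C)O[C@H]1CCl | intermediate
23 | lithium (3S)-1-chloro-3,7-dimethylocta-1,6-dien-3-olate (C1=C2 geometry not defined) | CC(C)=CCC[C@](C)(O[Li])C=CCl | intermediate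
24 | (3S)-3,7-dimethyloct-6-en-1-yn-3-ol | CC(C)=CCC[C@](C)(O)C#C | intermediate
25 | (1E,3S)-3,7-dimethyl-1-(tributylstannyl)octa-1,6-dien-3-ol | CC(C)=CCC[C@](C)(O)/C=C/[Sn](CCCC)(CCCC)CCCC | intermediate
26 | (2S)-6-{[tert-butyl(dimethyl)silyl]oxy}-2-[(3E,6E,8S)-8-hydroxy-4,8,12-trimethyltrideca-3,6,11-trien-1-yl]-2,8-dimethyl-2H-chromene | CC(C)=CCC[C@](C)(O)/C=C/C/C(C)=C/CC[C@@]1(C)C=Cc2cc(O[Si](C)(C)C(C)(C)C)cc(C)c2O1 | intermediate
27 | (2S)-2-[(3E,6E,8S)-8-hydroxy-4,8,12-trimethyltrideca-3,6,11-trien-1-yl]-2,8-dimethyl-2H-chromen-6-ol | CC(C)=CCC[C@](C)(O)/C=C/C/C(C)=C/CC[C@@]1(C)C=Cc2cc(O)cc(C)c2O1 | target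

**Step count**
Total: 19 steps. Longest linear sequence: 16 steps (steps 1–14, 18, 19 from geraniol); the stannane branch is steps 1, 15, 16, 17.

**Steps most likely to fail**

1. Step 8 (proposed new method). The oxidative coupling of the electron-rich ynol-ether alkyne with the terminal alkyne may be slower than homotrimerisation of 13, or than hydration or thermal fragmentation of the ynol ether. The boronate alkyne may also insert with boron next to C8. The fallback uses known reactions and forms the aryl C8a–O1 bond instead, so the C2–O bond is again never broken. It sets out from 24. Sonogashira coupling with 2-bromo-1-iodo-3-methylbenzene (PdCl2(PPh3)2, copper iodide CuI, Et3N, rt; the carbon–iodine bond reacts selectively) would give (3S)-1-(2-bromo-3-methylphenyl)-3,7-dimethyloct-6-en-1-yn-3-ol F1. Cis-selective semihydrogenation (H2, Pd/CaCO3 poisoned with Pb(OAc)2, quinoline) would give (1Z,3S)-1-(2-bromo-3-methylphenyl)-3,7-dimethylocta-1,6-dien-3-ol F2. Intramolecular palladium-catalysed C–O coupling of the tertiary alcohol with the aryl bromide (Pd(OAc)2, 2-(di-tert-butylphosphino)-1,1'-binaphthyl, Cs2CO3, toluene, 80 °C) would close ring B to (2S)-2,8-dimethyl-2-(4-methylpent-3-en-1-yl)-2H-chromene F3. Iridium-catalysed C–H borylation ([Ir(OMe)(cod)]2, 4,4'-di-tert-butyl-2,2'-bipyridine, B2pin2), directed by sterics to C6 as the only aromatic C–H flanked by two hydrogens, comes back to the route at 17.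

2. Step 6. The silyl group may migrate from the secondary propargylic oxygen to the tertiary alkoxide, so that the wrong oxygen is etherified, or the hindered alkoxide may add poorly to dichloroacetylene. The fallback never forms the alkoxide and sets out from 7. Formylation (acetic formic anhydride, pyridine, DMAP) would give (5S)-5,9-dimethyl-3-[(triisopropylsilyl)oxy]-1-(trimethylsilyl)dec-8-en-1-yn-5-yl formate F4. Dichloromethylenation of the formate (PPh3, CCl4, THF, 60 °C) would give the 2,2-dichloroethenyl ether F5. n-BuLi (2.2 equiv, −78 °C; chlorine–lithium exchange, Fritsch–Buttenberg–Wiechell-type hydride shift, deprotonation) would give lithium alkoxyacetylide 10, which is methylated as in step 6 to come back at 11.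

3. Step 4. The β-hydroxy aldehyde 4 may fragment by retro-aldol cleavage or dehydrate under the basic acetylide before addition occurs. The fallback changes the order of events and sets out from 2. Oxidation (SO3·pyridine, DMSO, Et3N) would give (2R,3S)-3-methyl-3-(4-methylpent-3-en-1-yl)oxirane-2-carbaldehyde F6. Addition of lithium (trimethylsilyl)acetylide would give 1-[(2S,3S)-3-methyl-3-(4-methylpent-3-en-1-yl)oxiran-2-yl]-3-(trimethylsilyl)prop-2-yn-1-ol F7. Silylation (TIPSOTf, 2,6-lutidine) would give its triisopropylsilyl ether F8. Hydride opening of the epoxide at the secondary carbon (LiEt3BH, THF, 0 °C to rt) comes back at 7.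

**Further compounds**
F1 | step 8 | (3S)-1-(2-bromo-3-methylphenyl)-3,7-dimethyloct-6-en-1-yn-3-ol | CC(C)=CCC[C@](C)(O)C#Cc1cccc(C)c1Br
F2 | step 8 | (1Z,3S)-1-(2-bromo-3-methylphenyl)-3,7-dimethylocta-1,6-dien-3-ol | CC(C)=CCC[C@](C)(O)/C=C\c1cccc(C)c1Br
F3 | step 8 | (2S)-2,8-dimethyl-2-(4-methylpent-3-en-1-yl)-2H-chromene | CC(C)=CCC[C@@]1(C)C=Cc2cccc(C)c2O1
F4 | step 6 | (5S)-5,9-dimethyl-3-[(triisopropylsilyl)oxy]-1-(trimethylsilyl)dec-8-en-1-yn-5-yl formate | CC(C)=CCC[C@](C)(OC=O)CC(O[Si](C(C)C)(C(C)C)C(C)C)C#C[Si](C)(C)C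
F5 | step 6 | (5S)-5-[(2,2-dichloroethenyl)oxy]-5,9-dimethyl-3-[(triisopropylsilyl)oxy]-1-(trimethylsilyl)dec-8-en-1-yne | CC(C)=CCC[C@](C)(OC=C(Cl)Cl)CC(O[Si](C(C)C)(C(C)C)C(C)C)C#C[Si](C)(C)C
F6 | step 4 | (2R,3S)-3-methyl-3-(4-methylpent-3-en-1-yl)oxirane-2-carbaldehyde | CC(C)=CCC[C@]1(C)O[C@H]1C=O
F7 | step 4 | 1-[(2S,3S)-3-methyl-3-(4-methylpent-3-en-1-yl)oxiran-2-yl]-3-(trimethylsilyl)prop-2-yn-1-ol (both carbinol epimers) | CC(C)=CCC[C@]1(C)O[C@H]1C(O)C#C[Si](C)(C)C
F8 | step 4 | triisopropylsilyl ether of F7 | CC(C)=CCC[C@]1(C)O[C@H]1C(O[Si](C(C)C)(C(C)C)C(C)C)C#C[Si](C)(C)C
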